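**Retrosynthetic overview**
- The four phenols are unmasked last by global O-demethylation of a tetramethyl ether; both CH2CH2 bridges come from one hydrogenation of a bis-stilbene.
- Ring A to ring B bridge: Wittig disconnection to (3-methoxybenzyl)triphenylphosphonium chloride and a diaryl ether aldehyde.
- Ring B–O–ring C ether: SNAr disconnection to 4-fluorobenzaldehyde and a stilbene phenol.
- Ring C to ring D bridge: Wittig disconnection to isovanillin and a 2,5-dimethoxybenzyl phosphonium salt, made from the benzyl chloride and PPh3.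
- No ring is formed: the four benzene rings are bought and joined in the order D + C, then B, then A.

Assumption: the target has no stereocentre and no stereogenic double bond, so it is achiral and there is no enantiomer to control; the stilbene intermediates are carried as E/Z mixtures (SMILES written without alkene geometry) because both isomers give the same product on hydrogenation.

**Route**

Step 1
Reactants: 1 2,5-dimethoxybenzyl chloride; 2 triphenylphosphine
Product: 3 (2,5-dimethoxybenzyl)triphenylphosphonium chloride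
Conditions: toluene, reflux, 16 h; filter the precipitated salt
Reagents that add atoms: none
Why: SN2 quaternisation of an electron-rich benzylic chloride by PPh3 gives the salt, which precipitates from toluene; no stereocentre is formed.

Step 2
Reactants: 3 (2,5-dimethoxybenzyl)triphenylphosphonium chloride; 4 isovanillin (3-hydroxy-4-methoxybenzaldehyde)
Product: 6 stilbene phenol 5-[2-(2,5-dimethoxyphenyl)ethenyl]-2-methoxyphenol (E/Z mixture), via (2,5-dimethoxybenzylidene)triphenylphosphorane 5 (not isolated)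
Conditions: KOtBu (2.3 equiv), THF, 0 °C to rt
Reagents that add atoms: none
Why: Wittig olefination in which the extra KOtBu covers the acidic phenol O–H, whose oxygen is meta to the aldehyde and so does not deactivate it; the semistabilised ylide gives an E/Z mixture that does not matter because the alkene is hydrogenated in step 5, and no stereocentre is formed.

Step 3
Reactants: 6 stilbene phenol 5-[2-(2,5-dimethoxyphenyl)ethenyl]-2-methoxyphenol; 7 4-fluorobenzaldehyde
Product: 8 diaryl ether aldehyde 4-{5-[2-(2,5-dimethoxyphenyl)ethenyl]-2-methoxyphenoxy}benzaldehyde (E/Z mixture)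
Conditions: K2CO3, DMF, 140 °C
Reagents that add atoms: none
Why: Nucleophilic aromatic substitution (SNAr, addition–elimination) in which the para-formyl group activates the C–F carbon toward the phenol oxygen under carbonate base; no stereocentre is formed.

Step 4
Reactants: 8 diaryl ether aldehyde; 9 (3-methoxybenzyl)triphenylphosphonium chloride
Product: 11 bis-stilbene 1,4-dimethoxy-2-[2-(4-methoxy-3-{4-[2-(3-methoxyphenyl)ethenyl]phenoxy}phenyl)ethenyl]benzene (E/Z mixture), via (3-methoxybenzylidene)triphenylphosphorane 10 (not isolated)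
Conditions: KOtBu (1.2 equiv), THF, 0 °C to rt
Reagents that add atoms: none
Why: Wittig olefination of an unhindered aryl aldehyde by a semistabilised benzylic ylide, tolerated by the ethers and the existing alkene; the alkene geometry is again irrelevant and no stereocentre is formed.

Step 5
Reactants: 11 bis-stilbene tetramethyl ether
Product: 12 1,4-dimethoxy-2-[2-(4-methoxy-3-{4-[2-(3-methoxyphenyl)ethyl]phenoxy}phenyl)ethyl]benzene
Conditions: H2 (1 atm), 10% Pd/C, EtOAc, rt
Reagents that add atoms: none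
Why: Heterogeneous catalytic hydrogenation saturates both stilbene double bonds of either geometry, while the aryl methyl ethers and the diaryl ether are inert at 1 atm and rt; each new carbon is a CH2, so no stereocentre arises.

Step 6
Reactants: 12 tetramethyl ether bis-bibenzyl
Product: 14 2-[2-(4-hydroxy-3-{4-[2-(3-hydroxyphenyl)ethyl]phenoxy}phenyl)ethyl]benzene-1,4-diol (the target), via tetrakis(dibromoboryloxy) intermediate 13 (not isolated)
Conditions: BBr3 (8 equiv), CH2Cl2, −78 °C to rt, N2; then H2O, 0 °C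
Reagents that add atoms: none
Why: Lewis acid-mediated aryl methyl ether cleavage, in which BBr3 binds each methoxy oxygen and bromide removes the methyl group by SN2, while the diaryl ether has no sp3 carbon to attack and survives; water then hydrolyses the B–O bonds to free the four phenols, and no stereocentre is involved.

**Compound list**

1 | 2,5-dimethoxybenzyl chloride (2-(chloromethyl)-1,4-dimethoxybenzene) | COc1ccc(OC)c(CCl)c1 | starting material
2 | triphenylphosphine | c1ccc(cc1)P(c1ccccc1)c1ccccc1 | starting material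
3 | (2,5-dimethoxybenzyl)triphenylphosphonium chloride | COc1ccc(OC)c(C[P+](c2ccccc2)(c2ccccc2)c2ccccc2)c1.[Cl-] | intermediate
4 | isovanillin (3-hydroxy-4-methoxybenzaldehyde) | COc1ccc(C=O)cc1O | starting material
5 | (2,5-dimethoxybenzylidene)triphenylphosphorane (ylide, not isolated) | COc1ccc(OC)c(C=P(c2ccccc2)(c2ccccc2)c2ccccc2)c1 | intermediate
6 | 5-[2-(2,5-dimethoxyphenyl)ethenyl]-2-methoxyphenol (E/Z mixture) | COc1ccc(OC)c(C=Cc2ccc(OC)c(O)c2)c1 | intermediate
7 | 4-fluorobenzaldehyde | O=Cc1ccc(F)cc1 | starting material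
8 | 4-{5-[2-(2,5-dimethoxyphenyl)ethenyl]-2-methoxyphenoxy}benzaldehyde (E/Z mixture) | COc1ccc(OC)c(C=Cc2ccc(OC)c(Oc3ccc(C=O)cc3)c2)c1 | intermediate
9 | (3-methoxybenzyl)triphenylphosphonium chloride | COc1cccc(C[P+](c2ccccc2)(c2ccccc2)c2ccccc2)c1.[Cl-] | starting material
10 | (3-methoxybenzylidene)triphenylphosphorane (ylide, not isolated) | COc1cccc(C=P(c2ccccc2)(c2ccccc2)c2ccccc2)c1 | intermediate
11 | 1,4-dimethoxy-2-[2-(4-methoxy-3-{4-[2-(3-methoxyphenyl)ethenyl]phenoxy}phenyl)ethenyl]benzene (E/Z mixture at both alkenes) | COc1cccc(C=Cc2ccc(Oc3cc(C=Cc4cc(OC)ccc4OC)ccc3OC)cc2)c1 | intermediate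
12 | 1,4-dimethoxy-2-[2-(4-methoxy-3-{4-[2-(3-methoxyphenyl)ethyl]phenoxy}phenyl)ethyl]benzene | COc1cccc(CCc2ccc(Oc3cc(CCc4cc(OC)ccc4OC)ccc3OC)cc2)c1 | intermediate
13 | tetrakis(dibromoboryloxy) intermediate (each of the four phenol oxygens of 14 carries BBr2; not isolated) | BrB(Br)Oc1cccc(CCc2ccc(Oc3cc(CCc4cc(OB(Br)Br)ccc4OB(Br)Br)ccc3OB(Br)Br)cc2)c1 | intermediate
14 | 2-[2-(4-hydroxy-3-{4-[2-(3-hydroxyphenyl)ethyl]phenoxy}phenyl)ethyl]benzene-1,4-diol (CNP0300581.0, achiral) | Oc1cccc(CCc2ccc(Oc3cc(CCc4cc(O)ccc4O)ccc3O)cc2)c1 | target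

**Step count and risks**

Total steps: 6. Longest linear sequence: 6 (the route is fully linear; 9 is bought).

The three steps most likely to fail:

Step 2, the Wittig reaction on a free phenolic aldehyde, where the potassium salt of isovanillin may be poorly soluble or the olefination may stall. The fallback forms the diaryl ether before the olefination and carries the second aldehyde as a nitrile. It sets out from 4: SNAr of 4 on 4-fluorobenzonitrile (K2CO3, DMF, 130 °C) gives 4-(5-formyl-2-methoxyphenoxy)benzonitrile F1. Wittig olefination of F1 by ylide 5 (from 3, KOtBu, THF) gives 4-{5-[2-(2,5-dimethoxyphenyl)ethenyl]-2-methoxyphenoxy}benzonitrile F2. Reduction of the nitrile with iBu2AlH (toluene, −78 °C, then 1 M HCl) gives the aldehyde, and the fallback comes back to the route at 8.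

Step 3, the SNAr at 140 °C, where the electron-rich stilbene phenol or the aldehyde may degrade under hot base. The fallback removes the alkene first and makes the ether by copper-mediated oxidative coupling at room temperature. It sets out from 6: hydrogenation (H2, 10% Pd/C, EtOAc) gives 5-[2-(2,5-dimethoxyphenyl)ethyl]-2-methoxyphenol F3. Chan–Lam coupling of F3 with 4-formylphenylboronic acid (Cu(OAc)2, pyridine, 4 Å molecular sieves, CH2Cl2, air, rt) gives 4-{5-[2-(2,5-dimethoxyphenyl)ethyl]-2-methoxyphenoxy}benzaldehyde F4. Wittig olefination of F4 by ylide 10 gives 1,4-dimethoxy-2-[2-(4-methoxy-3-{4-[2-(3-methoxyphenyl)ethenyl]phenoxy}phenyl)ethyl]benzene F5. Hydrogenation of F5 as in step 5 comes back to the route at 12.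

Step 6, the fourfold demethylation, where partly demethylated products are hard to separate and the hydroquinone product is sensitive to oxidation under the acidic work-up. The fallback carries all four phenols as benzyl ethers, so that one final hydrogenation both saturates the bridges and frees the phenols under neutral, reducing conditions. It sets out from 2, uses 7 again for the ether step, and comes back at 14.
- Ring A salt: 2 and commercial 3-(benzyloxy)benzyl bromide (toluene, reflux) give [3-(benzyloxy)benzyl]triphenylphosphonium bromide F6.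
- Ring D salt: commercial 2,5-bis(benzyloxy)benzaldehyde is reduced (NaBH4, MeOH) to [2,5-bis(benzyloxy)phenyl]methanol F7. Triphenylphosphine hydrobromide (MeCN, reflux) converts F7 into [2,5-bis(benzyloxy)benzyl]triphenylphosphonium bromide F8.
- First Wittig: KOtBu (2.3 equiv, THF) turns F8 into [2,5-bis(benzyloxy)benzylidene]triphenylphosphorane F9, which olefinates commercial 4-(benzyloxy)-3-hydroxybenzaldehyde to 2-(benzyloxy)-5-{2-[2,5-bis(benzyloxy)phenyl]ethenyl}phenol F10.
- Ether: SNAr of F10 on 7 (K2CO3, DMF, 140 °C) gives 4-(2-(benzyloxy)-5-{2-[2,5-bis(benzyloxy)phenyl]ethenyl}phenoxy)benzaldehyde F11.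
- Second Wittig: KOtBu (THF) turns F6 into [3-(benzyloxy)benzylidene]triphenylphosphorane F12, which converts F11 into 1,4-bis(benzyloxy)-2-[2-(4-(benzyloxy)-3-{4-[2-(3-(benzyloxy)phenyl)ethenyl]phenoxy}phenyl)ethenyl]benzene F13.
- End: H2 (1 atm), 10% Pd/C, EtOAc/MeOH, rt reduces both alkenes of F13 and cleaves the four benzyl ethers to give 14 directly.

**Further compounds**

F1 | step 2 | 4-(5-formyl-2-methoxyphenoxy)benzonitrile | COc1ccc(C=O)cc1Oc1ccc(C#N)cc1
F2 | step 2 | 4-{5-[2-(2,5-dimethoxyphenyl)ethenyl]-2-methoxyphenoxy}benzonitrile (E/Z mixture) | COc1ccc(OC)c(C=Cc2ccc(OC)c(Oc3ccc(C#N)cc3)c2)c1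
F3 | step 3 | 5-[2-(2,5-dimethoxyphenyl)ethyl]-2-methoxyphenol | COc1ccc(OC)c(CCc2ccc(OC)c(O)c2)c1
F4 | step 3 | 4-{5-[2-(2,5-dimethoxyphenyl)ethyl]-2-methoxyphenoxy}benzaldehyde | COc1ccc(OC)c(CCc2ccc(OC)c(Oc3ccc(C=O)cc3)c2)c1
F5 | step 3 | 1,4-dimethoxy-2-[2-(4-methoxy-3-{4-[2-(3-methoxyphenyl)ethenyl]phenoxy}phenyl)ethyl]benzene (E/Z mixture) | COc1cccc(C=Cc2ccc(Oc3cc(CCc4cc(OC)ccc4OC)ccc3OC)cc2)c1
F6 | step 6 | [3-(benzyloxy)benzyl]triphenylphosphonium bromide | [Br-].c1ccc(COc2cccc(C[P+](c3ccccc3)(c3ccccc3)c3ccccc3)c2)cc1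
F7 | step 6 | [2,5-bis(benzyloxy)phenyl]methanol | OCc1cc(OCc2ccccc2)ccc1OCc1ccccc1
F8 | step 6 | [2,5-bis(benzyloxy)benzyl]triphenylphosphonium bromide | [Br-].c1ccc(COc2ccc(OCc3ccccc3)c(C[P+](c3ccccc3)(c3ccccc3)c3ccccc3)c2)cc1
F9 | step 6 | [2,5-bis(benzyloxy)benzylidene]triphenylphosphorane | c1ccc(COc2ccc(OCc3ccccc3)c(C=P(c3ccccc3)(c3ccccc3)c3ccccc3)c2)cc1
F10 | step 6 | 2-(benzyloxy)-5-{2-[2,5-bis(benzyloxy)phenyl]ethenyl}phenol (E/Z mixture) | Oc1cc(C=Cc2cc(OCc3ccccc3)ccc2OCc2ccccc2)ccc1OCc1ccccc1
F11 | step 6 | 4-(2-(benzyloxy)-5-{2-[2,5-bis(benzyloxy)phenyl]ethenyl}phenoxy)benzaldehyde (E/Z mixture) | O=Cc1ccc(Oc2cc(C=Cc3cc(OCc4ccccc4)ccc3OCc3ccccc3)ccc2OCc2ccccc2)cc1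
F12 | step 6 | [3-(benzyloxy)benzylidene]triphenylphosphorane | c1ccc(COc2cccc(C=P(c3ccccc3)(c3ccccc3)c3ccccc3)c2)cc1
F13 | step 6 | 1,4-bis(benzyloxy)-2-[2-(4-(benzyloxy)-3-{4-[2-(3-(benzyloxy)phenyl)ethenyl]phenoxy}phenyl)ethenyl]benzene (E/Z mixture) | c1ccc(COc2cccc(C=Cc3ccc(Oc4cc(C=Cc5cc(OCc6ccccc6)ccc5OCc5ccccc5)ccc4OCc4ccccc4)cc3)c2)cc1
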